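The exocyclic C3–CH2O bond of the dihydrobenzofuran is made by uniting two fully elaborated halves: a racemic α-bromo deoxybenzoin (ring A carrying the feruloyloxypropyl chain, ring B on the C2 ketone) and an α-acyloxymethylzinc reagent that already carries the p-coumarate. A nickel/PyBox stereoconvergent Negishi coupling sets C3 and installs the coumaroyloxymethyl group in one operation. It exploits that C3 is benzylic to ring A and α to C2 held as a ketone, and that the attached CH2 bears an ester oxygen. Reduction of C2 and acid-mediated closure of the furan ring (O1–C2) by the ring A phenol then give the 2,3-trans ring, C3 dictating C2.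

Key step: step 12

Remark: TBS = tert-butyldimethylsilyl; ring A = benzo ring of the dihydrobenzofuran, ring B = 2-aryl group; C2/C3 are the dihydrobenzofuran positions.
Assumption: the sense of induction of the Ni/PyBox catalyst on this substrate cannot be assigned in advance; the route is written for the i-Pr-PyBox enantiomer that a scouting run shows to give (S)-20.

Step 1
Reactants: 1 4-(3-hydroxypropyl)-2-methoxyphenol (dihydroconiferyl alcohol)
Product: 2 2-bromo-4-(3-hydroxypropyl)-6-methoxyphenol
Conditions: NBS (1.0 equiv), MeCN, −20 → 0 °C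
Reagents that add atoms: N-bromosuccinimide, O=C1CCC(=O)N1Br
Why: Electrophilic aromatic bromination of the free phenol should go ortho to OH because the para position is blocked by the side chain, placing Br at the future C3a.

Step 2
Reactants: 2 2-bromo-4-(3-hydroxypropyl)-6-methoxyphenol
Product: 3 1-bromo-2-(TBS-oxy)-3-methoxy-5-[3-(TBS-oxy)propyl]benzene
Conditions: TBSCl (2.4 equiv), imidazole, DMF, rt
Reagents that add atoms: tert-butyldimethylsilyl chloride, CC(C)(C)[Si](C)(C)Cl
Why: Silyl ether formation masks both hydroxyls, and the alkyl and aryl TBS ethers can later be told apart by their acid lability.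

Step 3
Reactants: 4 1-(4-hydroxy-3-methoxyphenyl)ethan-1-one (acetovanillone)
Product: 5 1-[4-(TBS-oxy)-3-methoxyphenyl]ethan-1-one
Conditions: TBSCl, imidazole, DMF, rt
Reagents that add atoms: tert-butyldimethylsilyl chloride, CC(C)(C)[Si](C)(C)Cl
Why: Silyl ether formation protects the ring B phenol for the enolate, bromination and organozinc steps.

Step 4
Reactants: 3 1-bromo-2-(TBS-oxy)-3-methoxy-5-[3-(TBS-oxy)propyl]benzene; 5 1-[4-(TBS-oxy)-3-methoxyphenyl]ethan-1-one
Product: 6 1-[4-(TBS-oxy)-3-methoxyphenyl]-2-{2-(TBS-oxy)-3-methoxy-5-[3-(TBS-oxy)propyl]phenyl}ethan-1-one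
Conditions: Pd(OAc)2 (2 mol %), XPhos (4 mol %), K3PO4, toluene, 80 °C; 5 in slight excess
Reagents that add atoms: none
Why: Palladium-catalysed ketone α-arylation joins the acetyl CH3 (future C3) to ring A, and the weak base together with the ortho-substituted bromide should favour mono-arylation and spare the silyl ethers.

Step 5
Reactants: 6 the tris-TBS deoxybenzoin
Product: 7 2-[2-(TBS-oxy)-5-(3-hydroxypropyl)-3-methoxyphenyl]-1-[4-(TBS-oxy)-3-methoxyphenyl]ethan-1-one
Conditions: CSA (10 mol %), MeOH/CH2Cl2 1:1, 0 °C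
Reagents that add atoms: none
Why: Acid-catalysed methanolysis should cleave the primary alkyl silyl ether much faster than the two acid-stable aryl silyl ethers.

Step 6
Reactants: 8 (E)-ferulic acid
Product: 10 (E)-3-[4-(TBS-oxy)-3-methoxyphenyl]acrylic acid, via bis-TBS ferulate 9 (not isolated)
Conditions: TBSCl (2.3 equiv), imidazole, DMF, rt; then AcOH/THF/H2O, rt
Reagents that add atoms: tert-butyldimethylsilyl chloride, CC(C)(C)[Si](C)(C)Cl
Why: Bis-silylation followed by selective hydrolysis of the labile silyl ester leaves the phenol protected and the acid free.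

Step 7
Reactants: 7 the primary alcohol; 10 (E)-3-[4-(TBS-oxy)-3-methoxyphenyl]acrylic acid
Product: 11 3-{4-(TBS-oxy)-3-methoxy-5-[2-oxo-2-(4-(TBS-oxy)-3-methoxyphenyl)ethyl]phenyl}propyl (E)-3-[4-(TBS-oxy)-3-methoxyphenyl]acrylate
Conditions: EDC·HCl, DMAP (cat.), CH2Cl2, 0 °C → rt
Reagents that add atoms: none
Why: Steglich esterification of the only free hydroxyl installs the feruloyl ester before the sensitive late stage.

Step 8
Reactants: 11 the feruloylated deoxybenzoin
Product: 13 racemic α-bromo ketone of 11 (Br on the CH between ring A and the C2 carbonyl), via TMS enol ether 12 (not isolated)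
Conditions: TMSOTf, Et3N, CH2Cl2, 0 °C; cold NaHCO3 work-up; then NBS (1.0 equiv), THF, −78 °C
Reagents that add atoms: N-bromosuccinimide, O=C1CCC(=O)N1Br
Why: Soft enolisation gives the silyl enol ether, which NBS should brominate at carbon faster than the arenes or the cinnamate alkene; the centre is racemic by design because step 12 is stereoconvergent.

Step 9
Reactants: 14 (E)-p-coumaric acid
Product: 16 (E)-3-[4-(TBS-oxy)phenyl]acrylic acid, via bis-TBS coumarate 15 (not isolated)
Conditions: TBSCl (2.3 equiv), imidazole, DMF, rt; then AcOH/THF/H2O, rt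
Reagents that add atoms: tert-butyldimethylsilyl chloride, CC(C)(C)[Si](C)(C)Cl
Why: Bis-silylation and selective silyl ester hydrolysis, as in step 6.

Step 10
Reactants: 16 (E)-3-[4-(TBS-oxy)phenyl]acrylic acid
Product: 17 chloromethyl (E)-3-[4-(TBS-oxy)phenyl]acrylate
Conditions: ClCH2OSO2Cl (1.2 equiv), NaHCO3, Bu4NHSO4 (cat.), CH2Cl2/H2O, rt
Reagents that add atoms: chloromethyl chlorosulfate, ClCOS(=O)(=O)Cl
Why: Phase-transfer O-alkylation of the carboxylate displaces chlorosulfate, the better leaving group, and leaves the chloromethyl ester.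

Step 11
Reactants: 17 chloromethyl (E)-3-[4-(TBS-oxy)phenyl]acrylate
Product: 18 iodomethyl (E)-3-[4-(TBS-oxy)phenyl]acrylate
Conditions: NaI (3 equiv), acetone, rt, dark; used at once
Reagents that add atoms: sodium iodide, [Na+].[I-]
Why: Finkelstein exchange is driven by precipitation of NaCl and gives the iodide needed for zinc insertion.

Step 12
Reactants: 18 iodomethyl (E)-3-[4-(TBS-oxy)phenyl]acrylate; 13 racemic α-bromo ketone
Product: 20 (S)-configured ketone bearing the O-TBS-coumaroyloxymethyl group at C3, via acyloxymethylzinc iodide 19 (not isolated)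
Conditions: Zn dust (activated with 1,2-dibromoethane/TMSCl), THF, 10 °C; then 13, NiCl2·glyme (10 mol %), i-Pr-PyBox (13 mol %, the enantiomer that gives the (S)-ketone), glyme/THF, −30 °C; 19 in 1.6 equiv; cold neutral work-up, product used crude
Reagents that add atoms: none
Why: Proposed new method: a PyBox–Ni(I)–CH2OCOR species, formed by transmetalation from 19, abstracts bromine from 13 to give a planar C3 radical stabilised by ring A and by the C2 aryl ketone, and recombination with nickel followed by reductive elimination forges the C3–CH2 bond, so both enantiomers of 13 converge on one product. The closest known reaction type is the nickel/PyBox-catalysed stereoconvergent Negishi coupling of racemic α-bromo ketones and of racemic secondary benzylic bromides with organozinc halides; new here are the α-acyloxymethylzinc partner and the doubly activated bromide. No ring is closed in this step. The new C3 stereocentre is controlled by the chiral ligand on nickel in the radical-capture and reductive-elimination event, not by the substrate. The step needs C–C bond formation at C3 without enolisation (which would cause E1cB loss of the coumarate or racemisation) and without attack on either cinnamate ester; the non-basic organozinc, the low temperature and the chelate-stabilised, weakly nucleophilic α-acyloxymethylzinc should secure this.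

Step 13
Reactants: 20 the (S)-ketone
Product: 21 (2S)-3-hydroxy-2-aryl-3-aryl-propyl coumarate, i.e. the C2 carbinol of 20 as both carbinol epimers with C3 unchanged
Conditions: NaBH4, CeCl3·7H2O, MeOH/THF, −78 °C; AcOH quench at −78 °C
Reagents that add atoms: none
Why: Luche reduction should deliver 1,2-hydride addition to the aryl ketone faster than enolisation and spare both cinnamates, and the configuration of the new carbinol is irrelevant because step 14 ionises it.

Step 14
Reactants: 21 the carbinol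
Product: 23 (+)-boehmenan X, via pentahydroxy intermediate 22 (not isolated)
Conditions: TBAF (4.4 equiv), AcOH (4.4 equiv), THF, 0 °C; aqueous work-up; then TsOH·H2O (cat.), MeCN, 0 °C → rt, dilute
Reagents that add atoms: none
Why: Buffered fluoride removes the four aryl silyl groups, and acid then ionises the p-hydroxybenzylic C2 alcohol to a quinone-methide-type cation that the ring A phenol captures in an SN1 cycloetherification anti to the C3 substituent, so the fixed (S)-C3 sets (R)-C2 and the 2,3-trans ring.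

Compound list
1 | 4-(3-hydroxypropyl)-2-methoxyphenol (dihydroconiferyl alcohol) | COc1cc(CCCO)ccc1O | starting material
2 | 2-bromo-4-(3-hydroxypropyl)-6-methoxyphenol | COc1cc(CCCO)cc(Br)c1O | intermediate
3 | 1-bromo-2-(TBS-oxy)-3-methoxy-5-[3-(TBS-oxy)propyl]benzene | COc1cc(CCCO[Si](C)(C)C(C)(C)C)cc(Br)c1O[Si](C)(C)C(C)(C)C | intermediate
4 | 1-(4-hydroxy-3-methoxyphenyl)ethan-1-one (acetovanillone) | CC(=O)c1ccc(O)c(OC)c1 | starting material
5 | 1-[4-(TBS-oxy)-3-methoxyphenyl]ethan-1-one | CC(=O)c1ccc(O[Si](C)(C)C(C)(C)C)c(OC)c1 | intermediate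
6 | 1-[4-(TBS-oxy)-3-methoxyphenyl]-2-{2-(TBS-oxy)-3-methoxy-5-[3-(TBS-oxy)propyl]phenyl}ethan-1-one | COc1cc(CCCO[Si](C)(C)C(C)(C)C)cc(CC(=O)c2ccc(O[Si](C)(C)C(C)(C)C)c(OC)c2)c1O[Si](C)(C)C(C)(C)C | intermediate
7 | 2-[2-(TBS-oxy)-5-(3-hydroxypropyl)-3-methoxyphenyl]-1-[4-(TBS-oxy)-3-methoxyphenyl]ethan-1-one | COc1cc(CCCO)cc(CC(=O)c2ccc(O[Si](C)(C)C(C)(C)C)c(OC)c2)c1O[Si](C)(C)C(C)(C)C | intermediate
8 | (E)-ferulic acid | COc1cc(/C=C/C(=O)O)ccc1O | starting material
9 | TBS (E)-3-[4-(TBS-oxy)-3-methoxyphenyl]acrylate (silyl ester) | COc1cc(/C=C/C(=O)O[Si](C)(C)C(C)(C)C)ccc1O[Si](C)(C)C(C)(C)C | intermediate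
10 | (E)-3-[4-(TBS-oxy)-3-methoxyphenyl]acrylic acid | COc1cc(/C=C/C(=O)O)ccc1O[Si](C)(C)C(C)(C)C | intermediate
11 | 3-{4-(TBS-oxy)-3-methoxy-5-[2-oxo-2-(4-(TBS-oxy)-3-methoxyphenyl)ethyl]phenyl}propyl (E)-3-[4-(TBS-oxy)-3-methoxyphenyl]acrylate | COc1cc(/C=C/C(=O)OCCCc2cc(OC)c(O[Si](C)(C)C(C)(C)C)c(CC(=O)c3ccc(O[Si](C)(C)C(C)(C)C)c(OC)c3)c2)ccc1O[Si](C)(C)C(C)(C)C | intermediate
12 | (Z)-trimethylsilyl enol ether of 11 (OTMS on the ring B carbon, cis to ring A) | COc1cc(/C=C/C(=O)OCCCc2cc(OC)c(O[Si](C)(C)C(C)(C)C)c(/C=C(\O[Si](C)(C)C)c3ccc(O[Si](C)(C)C(C)(C)C)c(OC)c3)c2)ccc1O[Si](C)(C)C(C)(C)C | intermediate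
13 | racemic 3-{3-[1-bromo-2-oxo-2-(4-(TBS-oxy)-3-methoxyphenyl)ethyl]-4-(TBS-oxy)-5-methoxyphenyl}propyl (E)-3-[4-(TBS-oxy)-3-methoxyphenyl]acrylate | COc1cc(/C=C/C(=O)OCCCc2cc(OC)c(O[Si](C)(C)C(C)(C)C)c(C(Br)C(=O)c3ccc(O[Si](C)(C)C(C)(C)C)c(OC)c3)c2)ccc1O[Si](C)(C)C(C)(C)C | intermediate
14 | (E)-p-coumaric acid | OC(=O)/C=C/c1ccc(O)cc1 | starting material
15 | TBS (E)-3-[4-(TBS-oxy)phenyl]acrylate (silyl ester) | CC(C)(C)[Si](C)(C)OC(=O)/C=C/c1ccc(O[Si](C)(C)C(C)(C)C)cc1 | intermediate
16 | (E)-3-[4-(TBS-oxy)phenyl]acrylic acid | OC(=O)/C=C/c1ccc(O[Si](C)(C)C(C)(C)C)cc1 | intermediate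
17 | chloromethyl (E)-3-[4-(TBS-oxy)phenyl]acrylate | O=C(OCCl)/C=C/c1ccc(O[Si](C)(C)C(C)(C)C)cc1 | intermediate
18 | iodomethyl (E)-3-[4-(TBS-oxy)phenyl]acrylate | O=C(OCI)/C=C/c1ccc(O[Si](C)(C)C(C)(C)C)cc1 | intermediate
19 | (iodozincio)methyl (E)-3-[4-(TBS-oxy)phenyl]acrylate | O=C(OC[Zn]I)/C=C/c1ccc(O[Si](C)(C)C(C)(C)C)cc1 | intermediate
20 | (2S)-2-{2-(TBS-oxy)-3-methoxy-5-[3-((E)-O-TBS-feruloyloxy)propyl]phenyl}-3-oxo-3-[4-(TBS-oxy)-3-methoxyphenyl]propyl (E)-3-[4-(TBS-oxy)phenyl]acrylate | COc1cc(/C=C/C(=O)OCCCc2cc(OC)c(O[Si](C)(C)C(C)(C)C)c(c2)[C@@H](COC(=O)/C=C/c2ccc(O[Si](C)(C)C(C)(C)C)cc2)C(=O)c2ccc(O[Si](C)(C)C(C)(C)C)c(OC)c2)ccc1O[Si](C)(C)C(C)(C)C | intermediate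
21 | (2S)-3-hydroxy analogue of 20 (ketone reduced to CH–OH; both carbinol epimers) | COc1cc(/C=C/C(=O)OCCCc2cc(OC)c(O[Si](C)(C)C(C)(C)C)c(c2)[C@@H](COC(=O)/C=C/c2ccc(O[Si](C)(C)C(C)(C)C)cc2)C(O)c2ccc(O[Si](C)(C)C(C)(C)C)c(OC)c2)ccc1O[Si](C)(C)C(C)(C)C | intermediate
22 | fully desilylated 21 (four free phenols, free benzylic carbinol; both carbinol epimers) | COc1cc(/C=C/C(=O)OCCCc2cc(OC)c(O)c(c2)[C@@H](COC(=O)/C=C/c2ccc(O)cc2)C(O)c2ccc(O)c(OC)c2)ccc1O | intermediate
23 | (+)-boehmenan X, (2R,3S)-trans-dihydrobenzofuran | COc1cc(/C=C/C(=O)OCCCc2cc(OC)c3c(c2)[C@@H](COC(=O)/C=C/c2ccc(O)cc2)[C@H](c2ccc(O)c(OC)c2)O3)ccc1O | target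

Total step count: 14. Longest linear sequence: 9 steps (1, 2, 4, 5, 7, 8, 12, 13, 14).

Steps most likely to fail

Step 12. What may go wrong: transmetalation of the chelated α-acyloxymethylzinc to nickel is too slow, so the long-lived C3 radical is reduced or dimerises, or the ligand fails to control the C3 configuration. Fallback with known chemistry: the same bond is made by a catalytic asymmetric Mukaiyama aldol (hydroxymethylation). It sets out from silyl enol ether 12 (made from 11 as in step 8, NBS omitted). Aqueous formaldehyde with Sc(OTf)3 and a chiral 2,2'-bipyridine-diol ligand (DME/H2O, −20 °C) should give (S)-hydroxymethyl ketone F1. Immediate Luche reduction (NaBH4, CeCl3·7H2O, MeOH, −78 °C) gives 1,3-diol F2 as carbinol epimers. Selective Steglich acylation of the primary hydroxyl with acid 16 (EDC·HCl, cat. DMAP, CH2Cl2, −20 °C) returns to the route at 21.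

Step 13. What may go wrong: enolisation of the α-aryl ketone in the basic borohydride medium, leading to β-elimination of the coumarate or epimerisation at C3, or 1,3-acyl migration in the alkoxide formed. Fallback: instead of a nucleophilic borohydride, the ketone is reduced by electrophilic, catalyst-directed borane transfer, a Corey–Bakshi–Shibata reduction (Me-CBS oxazaborolidine, catecholborane, toluene, −78 °C), in which no basic hydride or alkoxide is present. It sets out from 20 and returns at 21 as a single carbinol epimer; no new compound arises (F0).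

Step 14. What may go wrong: the C2 cation loses the C3 proton (stilbene formation) or is captured intermolecularly by other phenols (oligomers) before the ring A phenol closes the ring. Fallback: the ring is closed through a neutral quinone methide under fluoride instead of through a cation under acid. It sets out from 21. Acetylation of the C2 carbinol (Ac2O, pyridine, cat. DMAP, 0 °C) gives benzylic acetate F3. TBAF (THF, 0 °C) then removes the four silyl groups, the ring B phenoxide expels acetate by 1,6-elimination to a p-quinone methide, and the ring A phenoxide adds to it anti to the C3 substituent. The route is rejoined at 23.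

Further compounds
F1 | step 12 | (2S)-3-hydroxy-2-{2-(TBS-oxy)-3-methoxy-5-[3-((E)-O-TBS-feruloyloxy)propyl]phenyl}-1-[4-(TBS-oxy)-3-methoxyphenyl]propan-1-one | COc1cc(/C=C/C(=O)OCCCc2cc(OC)c(O[Si](C)(C)C(C)(C)C)c(c2)[C@@H](CO)C(=O)c2ccc(O[Si](C)(C)C(C)(C)C)c(OC)c2)ccc1O[Si](C)(C)C(C)(C)C
F2 | step 12 | 1,3-diol from reduction of F1 (2S; both carbinol epimers) | COc1cc(/C=C/C(=O)OCCCc2cc(OC)c(O[Si](C)(C)C(C)(C)C)c(c2)[C@@H](CO)C(O)c2ccc(O[Si](C)(C)C(C)(C)C)c(OC)c2)ccc1O[Si](C)(C)C(C)(C)C
F0 | step 13 | none | none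
F3 | step 14 | C2 acetate of 21 (both epimers at the acetoxy carbon) | COc1cc(/C=C/C(=O)OCCCc2cc(OC)c(O[Si](C)(C)C(C)(C)C)c(c2)[C@@H](COC(=O)/C=C/c2ccc(O[Si](C)(C)C(C)(C)C)cc2)C(OC(C)=O)c2ccc(O[Si](C)(C)C(C)(C)C)c(OC)c2)ccc1O[Si](C)(C)C(C)(C)C
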